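Don't read a flat curve as an equilibrium.

| flask | substrate | enzyme | remark | time |
|---|---|---|---|---|
| ochre | 0.14 M | 10 µM (in portions, 2) | run made earlier; portions every 3.0 min |  |
| green | 0.22 M | 10 µM (in portions, 2) | run made earlier; portions every 3.0 min |  |
| teal | 0.10 M | 15 µM (in portions, 2) | run made earlier; portions every 3.0 min |  |
| flask | 0.10 M | 10 µM (in portions, 2) | the portions of enzyme follow each other after 3.0 min, the first at the start | 40 min |

- ochre (time / min: product / %, substrate / %): 6.00: 61.3, 37.5; 15.0: 75.1, 23.8; 20.0: 75.8, 23.7; 30.0: 76.8, 23.4; 40.0: 75.7, 24.3; 50.0: 76.6, 23.4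
- green (time / min: product / %, substrate / %): 4.00: 30.7, 70.3; 6.00: 43.6, 56.2; 8.00: 49.9, 50.0; 15.0: 54.6, 46.2; 20.0: 55.0, 45.3; 30.0: 55.6, 44.5; 50.0: 55.8, 45.1
- teal (time / min: product / %, substrate / %): 10.0: 94.4, 6.0; 20.0: 95.1, 4.7; 30.0: 96.2, 5.0; 40.0: 95.7, 3.8; 50.0: 95.3, 4.6

(each reading ± 0.5 percentage points)

- what may be going on: substrate + enzyme -> product + enzyme; enzyme -> spent catalyst B; enzyme + product -> spent catalyst A

1. concentration of product at 40 min, in M
2. concentration of substrate at 40 min, in M

Take the last rows. Product over substrate is 3.27 in ochre but 1.24 in green, so the two plateaus share no equilibrium ratio. Suspect the enzyme instead.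

Call product P, remaining substrate S and charged substrate F. Suppose enzyme dies in proportion to P and works at a speed proportional to S/(K+S), where K is the substrate level of half speed. Each small step of product then costs enzyme in proportion to P(K+S)/S.

Solve both ends. Far above K, the steps sum to P·P/2. Far below K (pseudo-first-order), they sum to K(F·ln(F/S) − P). Join the ends by adding them. That sum at the plateau is the enzyme budget B, set by the enzyme charge.

Ochre ends at 0.107 M product and green at 0.123 M. With equal charges, their budgets must match, which gives the reading K = 0.0409 M and B = 0.00968 M^2.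

Teal, unused so far, spends 0.0132 M^2, less than the 0.0145 M^2 its larger charge allows, so the budget is rough.

For the new flask I try 0.0100 M substrate left. That costs 0.00978 M^2, close to B, so I commit to 0.0900 M product.

The forecast says 0.088 M product (0.083 M to 0.092 M) and 0.012 M substrate (0.008 M to 0.017 M), a little less product than mine. Its grounds are its own fit, with K about 0.045 M, which it says “fits all three runs fairly well” and which gives about 89% conversion.

    substrate + enzyme → product + enzyme, rate k1*[substrate]*[enzyme]/(1 + ([substrate]/Km1) + ([product]/Kp1)) (3.60 mM, 6.40 mM, k = 16000 M⁻¹ s⁻¹)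
    enzyme → spent catalyst B (k = 2.30 × 10⁻⁴ s⁻¹)
    enzyme + product → spent catalyst A (k = 0.0530 M⁻¹ s⁻¹)

The flask gives 0.0899 M product and 0.0101 M substrate, which cost 0.00973 M^2 against B. A flask charged with 0.40 M substrate ends at 0.132 M product and costs 0.00983 M^2. At 3.26 min in the flask, enzyme has a half-life of 4.9 min through the step with product, shorter than 50 min through the step to spent catalyst B. At 40.0 min, spent catalyst A holds 93.0% of the charged enzyme and spent catalyst B 7.05%.

The runs were computed for an exercise; scatter was added.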